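The decision was to run the same charge of Q through different temperature histories, one of them, gamma, held cold and then warmed, and to read X at the same hour in each flask.

| flask | Q | temperature | time | remark |
|---|---|---|---|---|
| theta | 11 mM | −10 °C | 20 h |  |
| beta | 11 mM | −25 °C | 20 h |  |
| gamma | 11 mM |  | 20 h | at −25 °C until 4.0 h, from then on at 5 °C |
| epsilon | 11 mM | 5 °C | 20 h |  |

    Q → X (k1 = 0.61 h⁻¹, Ea1 = 92.0 kJ mol⁻¹)
    X → Z (k2 = 0.35 h⁻¹, Ea2 = 88.0 kJ mol⁻¹)
    Z → E (k3 = 0.28 h⁻¹, Ea3 = 80.0 kJ mol⁻¹)
    Q ⇌ L (K4 = 0.64, k4 = 0.20 h⁻¹, Ea4 = 83.0 kJ mol⁻¹, ΔH4 = −33.0 kJ mol⁻¹)
    2 Q → Q2 (k5 = 9.2 L mol⁻¹ h⁻¹, Ea5 = 48.0 kJ mol⁻¹)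
    (constants at 5 °C)

- which flask leads in amount of X, in percent of the Q charged ("all alike" within 1.5 percentage points) (theta / beta / gamma / epsilon / all alike)
- how much X is there at the end, in percent of the Q charged: theta
- how much X is there at the end, in percent of the Q charged: beta
- how much X is there at the end, in percent of the Q charged: gamma
- how much X is there at the end, in percent of the Q charged: epsilon

- in percentages every species weighs as the Q in it: one Q2 counts as two
- where a step has two of a species, its rate is k times that concentration squared, and two are used at each turn
- the list of constants is for 5 °C, to be carried to other temperatures by the activation energies and enthalpies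

Q goes to X, X to Z and Z to E, while Q also parks reversibly as L and pairs with itself. At 5 °C flask gamma shows an apparent contradiction. X is drained at 0.35 h⁻¹, so the 16.0 h spent warm should leave 0.370 % of any X standing at the change, and Q has a half-life of 1.14 h by its step to X. Yet the balance of Q below ends flask gamma with 2.26 % of the charge as X, far more than that count suggests.

That balance clears it up. In the reckoning made here, with pairing set aside, cQ falls at 0.810 h⁻¹ times cQ but is refilled from L at 0.312 h⁻¹ times cL, and L gains what Q hands it. Two coupled first-order balances have two decay constants, and the smaller is the pool constant, the rate at which Q and L fall together once the fast part has died, 0.209 h⁻¹, a halving time of 3.32 h. It lies below the drains of X and Z, so X late follows the pool down. The slow part carries 14.7 % of the charge. Counting the cold hold as idle, the tail gives the 2.26 % for gamma and 0.980 % for epsilon. Pairing, at 0.202 h⁻¹ at the start, was left out, so both should run high. This reckoning covers warm time, and theta and beta are left to the forecast.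

The forecast names theta, with 28.7 % in theta, 7.8 % in beta, 1.95 % in gamma and 0.87 % in epsilon. Its warm values stand lower than the reckoning here, on the ground that “Q and L decay on a slow mode of 0.209 /h, with the amplitude cut about 14% by dimerisation”.

The simulation puts theta ahead with 28.7 %, then beta with 7.76 %, gamma with 1.94 % and epsilon with 0.866 %, each within the forecast's range.

Flask gamma is not at rest at 20 h, for it still holds 6.64 % Z beside 74.3 % E. Left until 200 h, its X reads 0 % and its E 84.2 %, a stretch of 37.6 e-foldings of the pool constant. Run backwards, the pool constant carries the 1.94 % of flask gamma to 10.3 % for the same flask read at 12 h, and that neighbour reads 11.2 %.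

The constants used here were chosen freely; the run is a simulation.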